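The route rests on cutting the dihydropyran ring of the 4-arylchroman half at C2–C3 and C4–C4a: a Brønsted acid oxa-Povarov union of an aryl isopropenyl ether (O1–C2 in place) with the 6-vinylchromen-5-ol half. In one operation a chiral acid protonates the enol ether, the vinyl CH2 (C3) attacks C2, and the ortho-quinone methide formed at C4 is closed by C4a, setting the only stereocentre. The step exploits the C5 hydroxyl ortho to the vinyl group on the chromene ring as a hydrogen-bond handle, and C4a of the resorcinol ring as the one free carbon ortho to O1. Both prenyl groups travel as allyl groups and are unveiled by late cross-metathesis.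

Key step: step 11

Remarks on the chemistry (assumptions):
- Chroman numbering (O1, C2, C3, C4, C4a, C5 to C8, C8a) is used for both halves; the stereocentre of the target is C4 and is (R).
- The (R)-configured acid of step 11 is assumed to give the (4R) product; if the sense of induction is the opposite, the (S)-acid is used.
- Dihydroresveratrol is taken as a commercial starting material.

Step 1
Reactants: 1 dihydroresveratrol
Product: 2 1,3-bis(methoxymethoxy)-5-{2-[4-(methoxymethoxy)phenyl]ethyl}benzene
Conditions: MOMCl (4 equiv), iPr2NEt, CH2Cl2, 0 °C to rt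
Reagents that add atoms: chloromethyl methyl ether (MOMCl) COCCl
Why: Williamson-type O-alkylation of the three phenols gives acetal ethers that tolerate the later aryllithium.

Step 2
Reactants: 2 tris-MOM ether
Product: 3 2-bromo-1,5-bis(methoxymethoxy)-3-{2-[4-(methoxymethoxy)phenyl]ethyl}benzene
Conditions: NBS (1.0 equiv), MeCN, −20 to 0 °C
Reagents that add atoms: N-bromosuccinimide O=C1CCC(=O)N1Br
Why: Electrophilic aromatic bromination should go to the doubly activated resorcinol ring at the carbon next to the chain (para to one OMOM, ortho to the other), in preference to the carbon between the two ethers and to the monooxygenated ring.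

Step 3
Reactants: 3 aryl bromide
Product: 5 2-allyl-1,5-bis(methoxymethoxy)-3-{2-[4-(methoxymethoxy)phenyl]ethyl}benzene, via aryllithium 4 (not isolated)
Conditions: n-BuLi (1.05 equiv), THF, −78 °C; then allyl bromide (1.5 equiv), −78 °C to rt
Reagents that add atoms: allyl bromide C=CCBr
Why: Bromine–lithium exchange followed by SN2 alkylation of the OMOM-chelated aryllithium places the allyl group exactly at the former C–Br carbon.

Step 4
Reactants: 5 allyl tris-MOM ether
Product: 6 4-allyl-5-[2-(4-hydroxyphenyl)ethyl]benzene-1,3-diol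
Conditions: conc. HCl (cat.), MeOH, 50 °C
Reagents that add atoms: none
Why: Acid-catalysed transacetalisation to dimethoxymethane removes all three MOM groups, and an ortho-allylphenol, unlike an ortho-prenylphenol, should not cyclise under these conditions.

Step 5
Reactants: 6 allyl triol
Product: 7 2-allyl-5-(tert-butyldimethylsilyloxy)-3-{2-[4-(tert-butyldimethylsilyloxy)phenyl]ethyl}phenol
Conditions: TBSCl (2.05 equiv), imidazole, DMF, −20 to 0 °C
Reagents that add atoms: tert-butyldimethylsilyl chloride CC(C)(C)[Si](C)(C)Cl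
Why: Steric discrimination in silyl ether formation should silylate the two unhindered phenols ahead of the one flanked by the ortho-allyl group, and over- or mis-silylated material can be returned to 6 with fluoride.

Step 6
Reactants: 7 bis-silyl phenol
Product: 8 2-allyl-5-(tert-butyldimethylsilyloxy)-3-{2-[4-(tert-butyldimethylsilyloxy)phenyl]ethyl}phenyl isopropenyl ether
Conditions: isopropenylboronic acid pinacol ester (2 equiv), Cu(OAc)2 (2 equiv), pyridine, 4 Å MS, CH2Cl2, rt
Reagents that add atoms: isopropenylboronic acid pinacol ester CC(=C)B1OC(C)(C)C(C)(C)O1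
Why: Chan–Lam–Evans oxidative C–O coupling of a phenol with an alkenylboronate transfers the isopropenyl group to the only free hydroxyl and tolerates silyl ethers and the allyl group.

Step 7
Reactants: 6 allyl triol
Product: 10 3-allyl-4,6-dihydroxy-2-[2-(4-hydroxyphenyl)ethyl]benzaldehyde, via iminium chloride 9 (not isolated)
Conditions: POCl3 (1.3 equiv), DMF, MeCN, −10 °C to rt; then H2O, 50 °C
Reagents that add atoms: N,N-dimethylformamide CN(C)C=O (formyl carbon); water O (aldehyde oxygen)
Why: Vilsmeier–Haack formylation of a resorcinol occurs para to one hydroxyl and ortho to the other and not between them, which here is the single carbon next to the arylethyl chain, while the less activated 4-hydroxyphenyl ring should stay unformylated.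

Step 8
Reactants: 10 trihydroxy aldehyde
Product: 11 8-allyl-5-hydroxy-7-[2-(4-hydroxyphenyl)ethyl]-2,2-dimethyl-2H-chromene-6-carbaldehyde
Conditions: 3-methylbut-2-enal (2 equiv), ethylenediammonium diacetate (20 mol %), toluene, 110 °C
Reagents that add atoms: 3-methylbut-2-enal CC(C)=CC=O
Why: Formal [3+3] chromene annulation (Knoevenagel-type condensation at the only free ring carbon, then oxa-6π electrocyclisation) should close onto the hydroxyl that is not hydrogen-bonded to the aldehyde, as is usual for 2,4-dihydroxybenzaldehydes.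

Step 9
Reactants: 11 chromene aldehyde
Product: 12 8-allyl-7-{2-[4-(tert-butyldimethylsilyloxy)phenyl]ethyl}-5-hydroxy-2,2-dimethyl-2H-chromene-6-carbaldehyde
Conditions: TBSCl (1.1 equiv), imidazole, CH2Cl2, 0 °C
Reagents that add atoms: tert-butyldimethylsilyl chloride CC(C)(C)[Si](C)(C)Cl
Why: Silyl ether formation should select the 4-hydroxyphenyl group because the other phenol is flanked on both sides and locked in a hydrogen bond to the aldehyde.

Step 10
Reactants: 12 silylated chromene aldehyde
Product: 13 8-allyl-7-{2-[4-(tert-butyldimethylsilyloxy)phenyl]ethyl}-2,2-dimethyl-6-vinyl-2H-chromen-5-ol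
Conditions: Ph3PCH3Br (3.5 equiv), KOtBu (3.3 equiv), THF, 0 °C to rt
Reagents that add atoms: methyltriphenylphosphonium bromide C[P+](c1ccccc1)(c1ccccc1)c1ccccc1.[Br-]
Why: Wittig methylenation of the salicylaldehyde with excess ylide (the free phenol quenches one equivalent) should give the 2-vinylphenol.

Step 11
Reactants: 8 aryl isopropenyl ether; 13 6-vinylchromen-5-ol
Product: 16 (4R)-8-allyl-4-[8-allyl-7-{2-[4-(tert-butyldimethylsilyloxy)phenyl]ethyl}-5-hydroxy-2,2-dimethyl-2H-chromen-6-yl]-5-(tert-butyldimethylsilyloxy)-7-{2-[4-(tert-butyldimethylsilyloxy)phenyl]ethyl}-2,2-dimethylchroman, via aryloxocarbenium ion 14 (not isolated), via ortho-quinone methide 15 (not isolated)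
Conditions: (R)-3,3'-bis(2,4,6-triisopropylphenyl)-1,1'-binaphthalene-2,2'-diyl N-triflylphosphoramide (10 mol %), 5 Å MS, toluene, −40 to −20 °C; 8 (1.5 equiv) added slowly to 13 and the acid
Reagents that add atoms: none
Why: Proposed new method: the acid protonates the terminal carbon of enol ether 8 to give aryloxocarbenium ion 14, paired with the chiral anion that also hydrogen-bonds the C5 hydroxyl of 13; the vinyl CH2 of 13, a vinylogous phenol carbon, attacks C2 (C2–C3 bond), proton transfer gives ortho-quinone methide 15, and its exocyclic carbon C4 is attacked by C4a of the resorcinol ring (C4–C4a bond) before rearomatisation returns the catalyst. The closest known reactions are the Lewis acid-promoted oxa-Povarov reaction of aryloxocarbenium ions with styrenes and the chiral phosphoric acid-catalysed Povarov reaction of 2-hydroxystyrenes; new here is a ketone-derived aryloxocarbenium ion made from an enol ether under chiral Brønsted acid control. One ring is closed, the dihydropyran ring of the chroman, by 6-exo-trig attack of arene carbon C4a on the exocyclic quinone methide carbon (an intramolecular Friedel–Crafts alkylation). The only stereocentre, C4, is set in that ring closure by the chiral acid, which stays hydrogen-bonded to the quinone methide oxygen and should shield one face of C4. The step needs protonation of the enol ether in preference to the styrene and chromene, attack by the unhindered vinyl CH2 and not by the chromene C3 next to the quaternary carbon or by the allyl groups (chosen over prenyl because an ortho-prenyl group would trap the oxocarbenium ion in an intramolecular Prins reaction), and closure at C4a, the only free carbon ortho to O1 because C8 carries the allyl group. Slow addition of 8 keeps the oxocarbenium ion scarce and should limit self-condensation of the enol ether.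

Step 12
Reactants: 16 bis-allyl coupled chroman
Product: 17 (4R)-4-[7-{2-[4-(tert-butyldimethylsilyloxy)phenyl]ethyl}-5-hydroxy-2,2-dimethyl-8-(3-methylbut-2-enyl)-2H-chromen-6-yl]-5-(tert-butyldimethylsilyloxy)-7-{2-[4-(tert-butyldimethylsilyloxy)phenyl]ethyl}-2,2-dimethyl-8-(3-methylbut-2-enyl)chroman
Conditions: second-generation Grubbs catalyst (H2IMes)(PCy3)Cl2Ru=CHPh (10 mol %), 2-methylbut-2-ene (large excess), 1,4-benzoquinone (10 mol %), CH2Cl2, 40 °C
Reagents that add atoms: 2-methylbut-2-ene CC=C(C)C
Why: Olefin cross-metathesis of the two terminal allyl groups with 2-methylbut-2-ene should give the trisubstituted prenyl alkenes, which, like the hindered chromene double bond, are poor metathesis substrates and so persist.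

Step 13
Reactants: 17 tris-silyl ether
Product: 18 (4R)-4-[5-hydroxy-7-[2-(4-hydroxyphenyl)ethyl]-2,2-dimethyl-8-(3-methylbut-2-enyl)-2H-chromen-6-yl]-7-[2-(4-hydroxyphenyl)ethyl]-2,2-dimethyl-8-(3-methylbut-2-enyl)chroman-5-ol
Conditions: Bu4NF (3.5 equiv), AcOH (3.5 equiv), THF, 0 °C to rt
Reagents that add atoms: none
Why: Fluoride-mediated cleavage of the three aryl silyl ethers, buffered with acetic acid, should free the phenols without touching the alkenes or the benzylic stereocentre.

Compound list
1 | dihydroresveratrol, 5-[2-(4-hydroxyphenyl)ethyl]benzene-1,3-diol | Oc1ccc(CCc2cc(O)cc(O)c2)cc1 | starting material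
2 | 1,3-bis(methoxymethoxy)-5-{2-[4-(methoxymethoxy)phenyl]ethyl}benzene | COCOc1ccc(CCc2cc(OCOC)cc(OCOC)c2)cc1 | intermediate
3 | 2-bromo-1,5-bis(methoxymethoxy)-3-{2-[4-(methoxymethoxy)phenyl]ethyl}benzene | COCOc1ccc(CCc2cc(OCOC)cc(OCOC)c2Br)cc1 | intermediate
4 | aryllithium from 3 (lithium in place of bromine) | COCOc1ccc(CCc2cc(OCOC)cc(OCOC)c2[Li])cc1 | intermediate (not isolated)
5 | 2-allyl-1,5-bis(methoxymethoxy)-3-{2-[4-(methoxymethoxy)phenyl]ethyl}benzene | COCOc1ccc(CCc2cc(OCOC)cc(OCOC)c2CC=C)cc1 | intermediate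
6 | 4-allyl-5-[2-(4-hydroxyphenyl)ethyl]benzene-1,3-diol | Oc1ccc(CCc2cc(O)cc(O)c2CC=C)cc1 | intermediate
7 | 2-allyl-5-(tert-butyldimethylsilyloxy)-3-{2-[4-(tert-butyldimethylsilyloxy)phenyl]ethyl}phenol | C=CCc1c(O)cc(O[Si](C)(C)C(C)(C)C)cc1CCc1ccc(O[Si](C)(C)C(C)(C)C)cc1 | intermediate
8 | isopropenyl ether of 7 (prop-1-en-2-yl on the phenol oxygen next to the allyl group) | C=CCc1c(OC(C)=C)cc(O[Si](C)(C)C(C)(C)C)cc1CCc1ccc(O[Si](C)(C)C(C)(C)C)cc1 | intermediate
9 | N,N-dimethyliminium chloride of aldehyde 10 (ArCH=NMe2+ Cl−) | C=CCc1c(O)cc(O)c(C=[N+](C)C)c1CCc1ccc(O)cc1.[Cl-] | intermediate (not isolated)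
10 | 3-allyl-4,6-dihydroxy-2-[2-(4-hydroxyphenyl)ethyl]benzaldehyde | C=CCc1c(O)cc(O)c(C=O)c1CCc1ccc(O)cc1 | intermediate
11 | 8-allyl-5-hydroxy-7-[2-(4-hydroxyphenyl)ethyl]-2,2-dimethyl-2H-chromene-6-carbaldehyde | C=CCc1c(CCc2ccc(O)cc2)c(C=O)c(O)c2c1OC(C)(C)C=C2 | intermediate
12 | 8-allyl-7-{2-[4-(tert-butyldimethylsilyloxy)phenyl]ethyl}-5-hydroxy-2,2-dimethyl-2H-chromene-6-carbaldehyde | C=CCc1c(CCc2ccc(O[Si](C)(C)C(C)(C)C)cc2)c(C=O)c(O)c2c1OC(C)(C)C=C2 | intermediate
13 | 8-allyl-7-{2-[4-(tert-butyldimethylsilyloxy)phenyl]ethyl}-2,2-dimethyl-6-vinyl-2H-chromen-5-ol | C=CCc1c(CCc2ccc(O[Si](C)(C)C(C)(C)C)cc2)c(C=C)c(O)c2c1OC(C)(C)C=C2 | intermediate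
14 | aryloxocarbenium ion from 8 (ArO+=CMe2; cation shown, counter-ion is the anion of the chiral acid) | C=CCc1c([O+]=C(C)C)cc(O[Si](C)(C)C(C)(C)C)cc1CCc1ccc(O[Si](C)(C)C(C)(C)C)cc1 | intermediate (not isolated)
15 | ortho-quinone methide: chromene half as 5-oxo-6-alkylidene dienone, its exocyclic CH (C4) joined through CH2 (C3) to the C(CH3)2–O–aryl unit from 8 | C=CCc1c(OC(C)(C)CC=C2C(=O)C3=C(OC(C)(C)C=C3)C(CC=C)=C2CCc2ccc(O[Si](C)(C)C(C)(C)C)cc2)cc(O[Si](C)(C)C(C)(C)C)cc1CCc1ccc(O[Si](C)(C)C(C)(C)C)cc1 | intermediate (not isolated)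
16 | (4R)-4-arylchroman: bis-allyl, tris-TBS coupled product (full name in step 11) | C=CCc1c(CCc2ccc(O[Si](C)(C)C(C)(C)C)cc2)c([C@H]2CC(C)(C)Oc3c(CC=C)c(CCc4ccc(O[Si](C)(C)C(C)(C)C)cc4)cc(O[Si](C)(C)C(C)(C)C)c32)c(O)c2c1OC(C)(C)C=C2 | intermediate
17 | (4R)-bis-prenyl, tris-TBS ether of the target (full name in step 12) | CC(C)=CCc1c(CCc2ccc(O[Si](C)(C)C(C)(C)C)cc2)c([C@H]2CC(C)(C)Oc3c(CC=C(C)C)c(CCc4ccc(O[Si](C)(C)C(C)(C)C)cc4)cc(O[Si](C)(C)C(C)(C)C)c32)c(O)c2c1OC(C)(C)C=C2 | intermediate
18 | CNP0103951.1, (4R)-4-[5-hydroxy-7-[2-(4-hydroxyphenyl)ethyl]-2,2-dimethyl-8-(3-methylbut-2-enyl)-2H-chromen-6-yl]-7-[2-(4-hydroxyphenyl)ethyl]-2,2-dimethyl-8-(3-methylbut-2-enyl)chroman-5-ol | CC(C)=CCc1c(CCc2ccc(O)cc2)c([C@H]2CC(C)(C)Oc3c(CC=C(C)C)c(CCc4ccc(O)cc4)cc(O)c32)c(O)c2c1OC(C)(C)C=C2 | target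

Total step count: 13. Longest linear sequence: 11 steps (steps 1 to 4, then 7 to 13); the other branch (steps 5 and 6) joins at step 11.

Steps most likely to fail

Step 11 (Proposed new method). The oxocarbenium ion may be consumed by self-condensation of the enol ether, by hydrolysis, or by the allyl or chromene alkenes before the vinyl group captures it. The quinone methide may also close with poor facial selectivity, or the product may racemise by reversible ring opening under the acid. The fallback uses known chemistry with a different bond set, the acid-promoted hydroarylation of a 2,2-dimethylchromene by a phenol, followed by resolution. It sets out from 7. Chromene annulation with 3-methylbut-2-enal (PhB(OH)2, AcOH, toluene, reflux) at the only free ortho carbon would give 8-allyl-5-(tert-butyldimethylsilyloxy)-7-{2-[4-(tert-butyldimethylsilyloxy)phenyl]ethyl}-2,2-dimethyl-2H-chromene F1. Cross-metathesis with 2-methylbut-2-ene (second-generation Grubbs catalyst) would give the 8-prenyl chromene F2. Bu4NF/AcOH would give 7-[2-(4-hydroxyphenyl)ethyl]-2,2-dimethyl-8-(3-methylbut-2-enyl)-2H-chromen-5-ol F3. Catalytic CF3CO2H in CH2Cl2 at 0 °C would protonate C3 of one molecule and let C6 of a second one attack C4, giving racemic 18 F4; the reaction would be stopped at partial conversion to limit oligomers. Preparative HPLC on a chiral stationary phase would then deliver 18, where the fallback meets the route.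

Step 6. Transmetalation at the ortho-substituted phenol may be slow, so that protodeboronation and homocoupling of the alkenylboronate win. The fallback builds the enol ether by ester methylenation instead of C–O coupling. It sets out from 7: acetylation (Ac2O, pyridine, DMAP) would give 2-allyl-5-(tert-butyldimethylsilyloxy)-3-{2-[4-(tert-butyldimethylsilyloxy)phenyl]ethyl}phenyl acetate F5. Methylenation of the ester carbonyl with the Tebbe reagent Cp2Ti(μ-CH2)(μ-Cl)AlMe2 (THF, pyridine, −40 to 0 °C) would then give 8, where it rejoins the route.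

Step 7. Positional selectivity may be lost (formylation between the two hydroxyls), and O-formylation or chlorination may compete on the unprotected triol. The fallback introduces the formyl carbon by halogen–metal exchange on the protected series. It sets out from 5. NBS in MeCN should brominate the last open carbon next to the chain, giving 4-allyl-2-bromo-1,5-bis(methoxymethoxy)-3-{2-[4-(methoxymethoxy)phenyl]ethyl}benzene F6. n-BuLi in THF at −78 °C would give the aryllithium F7, and a DMF quench would give 3-allyl-4,6-bis(methoxymethoxy)-2-{2-[4-(methoxymethoxy)phenyl]ethyl}benzaldehyde F8. HCl in MeOH would then remove the MOM groups and return the route at 10.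

Further compounds
F1 | step 11 | 8-allyl-5-(tert-butyldimethylsilyloxy)-7-{2-[4-(tert-butyldimethylsilyloxy)phenyl]ethyl}-2,2-dimethyl-2H-chromene | C=CCc1c(CCc2ccc(O[Si](C)(C)C(C)(C)C)cc2)cc(O[Si](C)(C)C(C)(C)C)c2c1OC(C)(C)C=C2
F2 | step 11 | 5-(tert-butyldimethylsilyloxy)-7-{2-[4-(tert-butyldimethylsilyloxy)phenyl]ethyl}-2,2-dimethyl-8-(3-methylbut-2-enyl)-2H-chromene | CC(C)=CCc1c(CCc2ccc(O[Si](C)(C)C(C)(C)C)cc2)cc(O[Si](C)(C)C(C)(C)C)c2c1OC(C)(C)C=C2
F3 | step 11 | 7-[2-(4-hydroxyphenyl)ethyl]-2,2-dimethyl-8-(3-methylbut-2-enyl)-2H-chromen-5-ol | CC(C)=CCc1c(CCc2ccc(O)cc2)cc(O)c2c1OC(C)(C)C=C2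
F4 | step 11 | racemic 18 | CC(C)=CCc1c(CCc2ccc(O)cc2)c(C2CC(C)(C)Oc3c(CC=C(C)C)c(CCc4ccc(O)cc4)cc(O)c32)c(O)c2c1OC(C)(C)C=C2
F5 | step 6 | 2-allyl-5-(tert-butyldimethylsilyloxy)-3-{2-[4-(tert-butyldimethylsilyloxy)phenyl]ethyl}phenyl acetate | C=CCc1c(OC(C)=O)cc(O[Si](C)(C)C(C)(C)C)cc1CCc1ccc(O[Si](C)(C)C(C)(C)C)cc1
F6 | step 7 | 4-allyl-2-bromo-1,5-bis(methoxymethoxy)-3-{2-[4-(methoxymethoxy)phenyl]ethyl}benzene | COCOc1ccc(CCc2c(Br)c(OCOC)cc(OCOC)c2CC=C)cc1
F7 | step 7 | aryllithium from F6 (lithium in place of bromine) | COCOc1ccc(CCc2c([Li])c(OCOC)cc(OCOC)c2CC=C)cc1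
F8 | step 7 | 3-allyl-4,6-bis(methoxymethoxy)-2-{2-[4-(methoxymethoxy)phenyl]ethyl}benzaldehyde | COCOc1ccc(CCc2c(C=O)c(OCOC)cc(OCOC)c2CC=C)cc1
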